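**Retrosynthetic overview**
- The target is cut at the C5–OH bond, giving 2-hentriacontyl-7-hydroxy-8-methylchromone. The 5-OH goes in last by C4=O-directed peri-C–H functionalisation, so the 5,7-dihydroxy-8-methyl pattern is fixed and no 6-/8-methyl isomer can arise.
- The pyranone ring is cut at O1–C2: cyclodehydration of an o-hydroxyaryl β-diketone, made by C-acylating 2',4'-dihydroxy-3'-methylacetophenone with activated dotriacontanoic acid.
- The C32 acid is cut into C22 + C10: Cu-catalysed coupling of docosylmagnesium bromide with 10-bromodecanoic acid.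
- Ring order: the benzene ring is bought, the pyranone ring is closed in step 2, and no further ring is formed.

Assumption: the target has no stereocentre and no stereogenic double bond (it is achiral), so no stereocontrol is needed; the side chain is read as n-hentriacontyl (C31).

**Route**

Step 1
Reactants: 1 1-bromodocosane; 2 10-bromodecanoic acid
Product: 5 dotriacontanoic acid, via docosylmagnesium bromide 3 (not isolated), via chloromagnesium 10-bromodecanoate 4 (not isolated)
Conditions: (i) 1 (1.3 equiv), Mg, THF, 50 °C; (ii) 2, MeMgCl (1.0 equiv), THF, −20 °C; (iii) Li2CuCl4 (3 mol %), add 3, −20 → 20 °C; aq HCl; recrystallise (toluene/acetone)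
Reagents that add atoms: none
Why: Kochi-type Cu-catalysed sp3–sp3 Grignard cross-coupling, in which the cuprate from 3 displaces the primary bromide of 4 much faster than RMgX adds to the magnesium carboxylate; no stereocentre is formed.

Step 2
Reactants: 5 dotriacontanoic acid; 6 1-(2,4-dihydroxy-3-methylphenyl)ethan-1-one
Product: 10 2-hentriacontyl-7-hydroxy-8-methyl-4H-chromen-4-one, via N-dotriacontanoylimidazole 7 (not isolated), via trilithiated ketone 8 (not isolated), via beta-diketone 9 (not isolated)
Conditions: (i) 5, CDI (1.05 equiv), THF, 50 °C; (ii) 6, LiHMDS (4.3 equiv), THF, −78 → −10 °C, then warm THF solution of 7, −20 °C → rt; aq HCl; (iii) crude 9, AcOH, H2SO4 (cat.), 100 °C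
Reagents that add atoms: none
Why: Claisen-type C-acylation of the polylithiated o-hydroxyacetophenone (phenols masked as Li phenoxides, the extra base absorbs the acidic β-diketone), then acid-catalysed cyclodehydration (2'-OH attacks the enolised distal carbonyl, water is lost) forms the O1–C2 bond; only one OH is ortho to the acyl group, so the 7-OH/8-Me pattern is unambiguous; no stereocentre.

Step 3
Reactants: 10 2-hentriacontyl-7-hydroxy-8-methyl-4H-chromen-4-one
Product: 14 2-hentriacontyl-5,7-dihydroxy-8-methyl-4H-chromen-4-one, via 7-O-Bpin chromone 11 (not isolated), via 5-Bpin 7-O-Bpin chromone 12 (not isolated), via bis(O-Bpin) chromone 13 (not isolated)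
Conditions: (i) HBpin (1.2 equiv), octane, 60 °C; (ii) [Ir(OMe)(cod)]2 (2.5 mol %), AsPh3 (10 mol %), B2pin2 (1.3 equiv), octane, 120 °C; (iii) Me3NO (4 equiv), THF, 50 °C; aq NH4Cl / 1 M HCl
Reagents that add atoms: trimethylamine N-oxide, C[N+](C)(C)[O-]
Why: Proposed new method: one-pot peri-C5–H hydroxylation of an unprotected hydroxychromone by transient O-borylation, pyranone-carbonyl-directed Ir-catalysed C–H borylation and amine-oxide oxidation; the O-Bpin mask removes the acidic phenol, the Lewis-basic C4=O binds the mono-arsine-ligated Ir tris(boryl) complex (one vacant site) and delivers it to the only C–H that can close a five-membered iridacycle (C5–H; C2 carries no H, C3–H would need a four-membered cycle, C6–H is undirected), C–B reductive elimination gives 12, and Me3NO converts C–B into C–O at the same carbon by a 1,2-aryl shift without touching the enone, the borate esters being hydrolysed on work-up, while the hydrocarbon solvent dissolves the C31 lipid; the closest known reaction types are ketone- and ester-directed Ir-catalysed ortho-C–H borylation of simple arenes with monodentate arsine or electron-poor phosphine ligands, traceless O-Bpin masking of phenols in Ir borylation, and N-oxide oxidation of arylboronates, and to my knowledge neither directed borylation at the chromone peri position nor this one-pot sequence on a free hydroxychromone has been shown; no stereocentre.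

**Compound list**
1 | 1-bromodocosane | CCCCCCCCCCCCCCCCCCCCCCBr | starting material
2 | 10-bromodecanoic acid | OC(=O)CCCCCCCCCBr | starting material
3 | docosylmagnesium bromide | CCCCCCCCCCCCCCCCCCCCCC[Mg]Br | intermediate
4 | chloromagnesium 10-bromodecanoate | BrCCCCCCCCCC(=O)O[Mg]Cl | intermediate
5 | dotriacontanoic acid | CCCCCCCCCCCCCCCCCCCCCCCCCCCCCCCC(=O)O | intermediate
6 | 1-(2,4-dihydroxy-3-methylphenyl)ethan-1-one (2',4'-dihydroxy-3'-methylacetophenone) | CC(=O)c1ccc(O)c(C)c1O | starting material
7 | 1-(1H-imidazol-1-yl)dotriacontan-1-one (N-dotriacontanoylimidazole) | CCCCCCCCCCCCCCCCCCCCCCCCCCCCCCCC(=O)n1ccnc1 | intermediate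
8 | trilithium enolate bis(phenoxide) of 6 | [Li+].[Li+].[Li+].C=C([O-])c1ccc([O-])c(C)c1[O-] | intermediate
9 | 1-(2,4-dihydroxy-3-methylphenyl)tetratriacontane-1,3-dione | CCCCCCCCCCCCCCCCCCCCCCCCCCCCCCCC(=O)CC(=O)c1ccc(O)c(C)c1O | intermediate
10 | 2-hentriacontyl-7-hydroxy-8-methyl-4H-chromen-4-one | CCCCCCCCCCCCCCCCCCCCCCCCCCCCCCCc1cc(=O)c2ccc(O)c(C)c2o1 | intermediate
11 | 2-hentriacontyl-8-methyl-7-[(4,4,5,5-tetramethyl-1,3,2-dioxaborolan-2-yl)oxy]-4H-chromen-4-one | CCCCCCCCCCCCCCCCCCCCCCCCCCCCCCCc1cc(=O)c2ccc(OB3OC(C)(C)C(C)(C)O3)c(C)c2o1 | intermediate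
12 | 2-hentriacontyl-8-methyl-5-(4,4,5,5-tetramethyl-1,3,2-dioxaborolan-2-yl)-7-[(4,4,5,5-tetramethyl-1,3,2-dioxaborolan-2-yl)oxy]-4H-chromen-4-one | CCCCCCCCCCCCCCCCCCCCCCCCCCCCCCCc1cc(=O)c2c(B3OC(C)(C)C(C)(C)O3)cc(OB4OC(C)(C)C(C)(C)O4)c(C)c2o1 | intermediate
13 | 2-hentriacontyl-8-methyl-5,7-bis[(4,4,5,5-tetramethyl-1,3,2-dioxaborolan-2-yl)oxy]-4H-chromen-4-one | CCCCCCCCCCCCCCCCCCCCCCCCCCCCCCCc1cc(=O)c2c(OB3OC(C)(C)C(C)(C)O3)cc(OB4OC(C)(C)C(C)(C)O4)c(C)c2o1 | intermediate
14 | 2-hentriacontyl-5,7-dihydroxy-8-methyl-4H-chromen-4-one | CCCCCCCCCCCCCCCCCCCCCCCCCCCCCCCc1cc(=O)c2c(O)cc(O)c(C)c2o1 | target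

**Summary**
Total step count: 3. Longest linear sequence: 3 (1 + 2 → 5 → 10 → 14).

Steps most likely to fail, in order of risk:

Step 3 (the proposed new step). Risks are Ir–H/HBpin reduction of the chromone enone, undirected borylation at C6 or C3, and slow metalation at the hindered peri position. The fallback uses known chemistry and sets out from 10. Acetylation (Ac2O, pyridine, DMAP, CH2Cl2) gives 2-hentriacontyl-8-methyl-4-oxo-4H-chromen-7-yl acetate F5. The known Ru(II)-catalysed ketone-directed C–H oxygenation ([RuCl2(p-cymene)]2 5 mol %, PhI(OCOCF3)2 2 equiv, TFA/TFAA/DCE, 80 °C) gives 7-acetoxy-2-hentriacontyl-8-methyl-4-oxo-4H-chromen-5-yl trifluoroacetate F6. Mild hydrolysis of both esters (K2CO3, MeOH/THF/H2O, rt, then dilute acid) comes back to the route at 14.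

Step 2. Risks are O- versus C-acylation, incomplete polyanion formation and poor solubility of the C32 acyl donor at low temperature. The fallback replaces intermolecular enolate acylation by an intramolecular O→C acyl transfer and sets out from 5 and 6. 5 is converted ((COCl)2, cat. DMF, CH2Cl2/toluene, 40 °C) into dotriacontanoyl chloride F3. 6 is bis-O-acylated (F3 2.2 equiv, pyridine, DMAP, toluene, 60 °C) to 4-acetyl-2-methyl-1,3-phenylene didotriacontanoate F4. Powdered KOH in pyridine (60 °C), then aqueous-methanolic KOH and acidification, effects the Baker–Venkataraman rearrangement of the ortho ester and saponifies the para ester (the released 5 is recovered). This comes back to the route at 9, which is cyclised with AcOH/H2SO4 as in step 2 to 10.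

Step 1. Risks are precipitation of the C22 Grignard, Wurtz homocoupling and difficult separation of waxy hydrocarbons. The fallback replaces the Cu-catalysed sp3–sp3 coupling by acetylide alkylation and hydrogenation and sets out from 1. Commercial 9-decynoic acid is doubly deprotonated (n-BuLi 2.1 equiv, THF/DMPU, −78 → 0 °C) to dilithium 9-decynoate acetylide F1. Alkylation with 1 (0 → 40 °C) gives dotriacont-9-ynoic acid F2. Hydrogenation (H2 1 atm, Pd/C, THF/EtOAc, 50 °C) comes back to the route at 5.

**Further compounds**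
F1 | step 1 | dilithium 9-decynoate acetylide (dianion of 9-decynoic acid) | [Li+].[Li+].[C-]#CCCCCCCCC(=O)[O-]
F2 | step 1 | dotriacont-9-ynoic acid | CCCCCCCCCCCCCCCCCCCCCCC#CCCCCCCCC(=O)O
F3 | step 2 | dotriacontanoyl chloride | CCCCCCCCCCCCCCCCCCCCCCCCCCCCCCCC(=O)Cl
F4 | step 2 | 4-acetyl-2-methyl-1,3-phenylene didotriacontanoate | CC(=O)c1ccc(OC(=O)CCCCCCCCCCCCCCCCCCCCCCCCCCCCCCC)c(C)c1OC(=O)CCCCCCCCCCCCCCCCCCCCCCCCCCCCCCC
F5 | step 3 | 2-hentriacontyl-8-methyl-4-oxo-4H-chromen-7-yl acetate | CCCCCCCCCCCCCCCCCCCCCCCCCCCCCCCc1cc(=O)c2ccc(OC(C)=O)c(C)c2o1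
F6 | step 3 | 7-acetoxy-2-hentriacontyl-8-methyl-4-oxo-4H-chromen-5-yl trifluoroacetate | CCCCCCCCCCCCCCCCCCCCCCCCCCCCCCCc1cc(=O)c2c(OC(=O)C(F)(F)F)cc(OC(C)=O)c(C)c2o1
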